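The reading comes at 10 d, and the next run hangs on it: keep this charge, or raise it so that a filter has crystals to collect.

substrate 0.25 M; time 10 d

- which holds at 10 d: what has brought the reaction to rest, or that it has not come to rest (forward and back rates have come level / it is still moving / all of the substrate has reacted)
- target at 10 d, in percent of the substrate charged

- amounts and yields of target count crystals too
- given per volume of solution although it is solid: crystals
- the reaction counts as stopped when no species that holds the substrate changes by six tenths of a point or more over the second half of the time
- run time (flask): 10 d

    substrate ⇌ intermediate A (K1 = 0.33, k1 = 0.0050 /s)
    intermediate A ⇌ intermediate B (K2 = 1.2, k2 = 1.3 × 10⁻⁵ /s)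
    intermediate A ⇌ target (K3 = 2.0, k3 = 3.8 × 10⁻⁴ /s)
    crystals ⇌ target, rate k4*(cs4 - [target]) while solid is left; crystals form when [target] > cs4 (cs4 = 0.060 M, k4 = 0.0010 /s)
    target ⇌ isomer of the product (K5 = 0.56, k5 = 3.2 × 10⁻⁴ /s)

Substrate passes through intermediate A to target, which also turns into the isomer of the product and can crystallise, while intermediate A exchanges with intermediate B. Intermediate B fills slowly, with a rate constant far below that of the path to target. While c intermediate A stays steady, its back constant gives a time of 1.07 d, shorter than the time to the reading. This reckoning therefore takes the flask to be at rest when read, which is thermodynamic control.

At rest each dissolved form stands in a constant ratio to c target: intermediate A 0.500, intermediate B 0.600, substrate 1.52, isomer of the product 0.56. Adding target itself and setting c target to the solubility 0.060 M gives the saturation charge, the charge at which the dissolved forms at rest just reach saturation with the last crystal gone: 0.2505 M. With these constants, a charge below it comes to rest without solid, and target then holds the share c solubility over saturation charge. A charge above it leaves the excess as crystals, and the share of target climbs.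

This flask's charge of 0.25 M stands close to the crossing and under it by 5.09 × 10⁻⁴ M, so the reckoning gives no crystals at rest and target at 23.95% of the charge. The next run should then be charged higher if crystals are wanted.

The forecast says forward and back rates have come level and 23.95%, holding that “Full equilibrium therefore has no solid”. The simulation gives forward and back rates have come level and target at 24.0%, with crystals at 5.88% of the charge at 1.00 d and 0% at 10.0 d.

In this flask half of the turnover of the path from intermediate A to intermediate B is done by 0.643 d, far earlier than the reading. By 2.00 d that path has 85% of its turnover behind it, and target reads 24.0% at 5.00 d and 24.0% at 100 d. The neighbour charged with 0.62 M stands above the saturation charge, which gives it target at 69.3% of its charge, crystals counted, and crystals at 59.6%. Its run gives 69.3% and 59.6%.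

The rate constants come from no measurement.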